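The syncarpic acid ring is cut across the two ring bonds that flank one C(=O)–CMe2 unit, which is then dimethylketene. With the trione ring numbered so that C4 carries the side chain and C1 is the ketone between the two CMe2 carbons, the ketene supplies C3 and C2. The acetyl enolate of methyl 2,2-dimethylacetoacetate (C4–C5–C6–C1) adds to the ketene carbonyl (bond C4–C3), and the resulting isobutyryl carbanion closes onto the ester (bond C2–C1) in one flask. This formal [4+2] annulation exploits the enolisation-blocking gem-dimethyl carbons C2 and C6. Knoevenagel condensation and a catalytic enantioselective Friedel–Crafts-type Michael addition of the acylphloroglucinol then set the single stereocentre.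

Key step: step 2

Assumption: the triketone units are drawn as the enol tautomer of the target structure; the cinchona squaramide in step 5 is defined as the pseudoenantiomer that gives the drawn configuration (Re-face attack, giving S), and which of the two that is would be established on first use.

Step 1
Reactants: 1 2-bromo-2-methylpropanoyl bromide
Product: 2 dimethylketene (2-methylprop-1-en-1-one), as a THF solution
Conditions: Zn dust (activated), THF, N2, 0 °C to rt; co-distilled with THF under reduced pressure into a −78 °C trap; used at once
Reagents that add atoms: none
Why: Zinc-mediated 1,2-dehalogenation of an α-bromoacyl bromide (the zinc enolate expels bromide) is the standard laboratory access to dimethylketene, which is kept under nitrogen because it forms peroxides with oxygen.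

Step 2
Reactants: 3 methyl 2,2-dimethyl-3-oxobutanoate; 2 dimethylketene
Product: 7 syncarpic acid (5-hydroxy-2,2,6,6-tetramethylcyclohex-4-ene-1,3-dione), via lithium enolate 4 (not isolated), via lithium diketonate 5 (not isolated), via dilithium dianion 6 (not isolated)
Conditions: LiN(i-Pr)2 (LDA, 1.05 equiv), THF, −78 °C; 2 (1.1 equiv) in THF, −78 °C; LiN(i-Pr)2 (1.3 equiv), −78 °C to rt; 1 M HCl
Reagents that add atoms: none
Why: The first base charge removes a proton from the only enolisable position of 3 (the acetyl CH3, since the ester α-carbon is quaternary) to give 4, whose carbon terminus should add to the carbonyl carbon of 2 (first new C–C bond; any O-adduct is a reversible ester enolate that funnels to the chelated C-adduct), and proton transfer then gives β-diketonate 5. The second base charge can only deprotonate the isobutyryl methine, and the tertiary carbanion of 6 should attack the methyl ester with loss of methoxide (second new C–C bond), leaving the trione as its delocalised lithium enolate, a thermodynamic sink that resists retro-Claisen opening. The closest known reaction types are C-acylation of lithium enolates by ketenes, the alkoxide-induced trimerisation of dimethylketene to hexamethylcyclohexane-1,3,5-trione, and Claisen cyclisation of 3,5-dioxoalkanoate anions to phloroglucinol-type rings. The six-membered ring closes by a 6-(enolendo)-exo-trig Dieckmann condensation. No stereocentre is formed. The step needs C- over O-acylation and a single site for each deprotonation, and both are secured by the substrate, because the two CMe2 groups block every alternative enolisation and the ketene offers one electrophilic carbon only.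

Step 3
Reactants: 7 syncarpic acid; 8 3-methylbutanal
Product: 10 2,2,4,4-tetramethyl-6-(3-methylbutylidene)cyclohexane-1,3,5-trione, via Mannich base 9 (not isolated)
Conditions: piperidine (1.1 equiv), CH2Cl2, rt; then cold 1 M HCl wash, dried, used at once
Reagents that add atoms: none
Why: Knoevenagel condensation of the acidic cyclic 1,3-dione with the aldehyde, in which piperidine traps the very electrophilic alkylidene as Mannich base 9 and so keeps a second molecule of 7 from adding, acid extraction of the amine then releasing 10 by retro-Mannich (E1cB) elimination.

Step 4
Reactants: 11 2-methylbenzene-1,3,5-triol; 12 3-phenylpropanoyl chloride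
Product: 13 3-phenyl-1-(2,4,6-trihydroxy-3-methylphenyl)propan-1-one
Conditions: AlCl3 (4 equiv), PhNO2, 60 °C; then ice/2 M HCl
Reagents that add atoms: none
Why: Friedel–Crafts C-acylation of the electron-rich triol, whose two free ring carbons are equivalent by symmetry, should stop after one acyl group because that group deactivates the ring, any aryl ester formed first being carried on by Fries rearrangement.

Step 5
Reactants: 10 2,2,4,4-tetramethyl-6-(3-methylbutylidene)cyclohexane-1,3,5-trione; 13 3-phenyl-1-(2,4,6-trihydroxy-3-methylphenyl)propan-1-one
Product: 14 5-hydroxy-2,2,6,6-tetramethyl-4-{(1S)-3-methyl-1-[2,4,6-trihydroxy-3-methyl-5-(3-phenylpropanoyl)phenyl]butyl}cyclohex-4-ene-1,3-dione (target)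
Conditions: 3,5-bis(trifluoromethyl)anilino squaramide derived from 9-amino-9-deoxy-epi-quinine or 9-amino-9-deoxy-epi-quinidine (10 mol %), of the pseudoenantiomeric series that gives the (S) adduct, CH2Cl2, −30 °C; cold 0.5 M HCl wash
Reagents that add atoms: none
Why: In this catalytic enantioselective Friedel–Crafts-type Michael addition the squaramide NH pair should hydrogen-bond a trione carbonyl of 10 while the quinuclidine nitrogen engages the acidic phenol of 13, so that the only free ring carbon of 13 adds to the Re face (ring carbon > CH2 > H) of the alkylidene carbon and the (S) stereocentre is set under catalyst control, the adduct being held as its stable enol.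

Compound list
1 | 2-bromo-2-methylpropanoyl bromide | CC(C)(Br)C(=O)Br | starting material
2 | dimethylketene (2-methylprop-1-en-1-one) | CC(C)=C=O | intermediate
3 | methyl 2,2-dimethyl-3-oxobutanoate | CC(=O)C(C)(C)C(=O)OC | starting material
4 | lithium enolate of 3 (lithium 4-methoxy-3,3-dimethyl-4-oxobut-1-en-2-olate) | C=C([O-])C(C)(C)C(=O)OC.[Li+] | intermediate
5 | lithium β-diketonate of methyl 2,2,6-trimethyl-3,5-dioxoheptanoate | CC(C)C(=O)C=C([O-])C(C)(C)C(=O)OC.[Li+] | intermediate
6 | dilithium dianion of methyl 2,2,6-trimethyl-3,5-dioxoheptanoate (deprotonated at C4 and C6) | CC(C)=C([O-])C=C([O-])C(C)(C)C(=O)OC.[Li+].[Li+] | intermediate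
7 | syncarpic acid (5-hydroxy-2,2,6,6-tetramethylcyclohex-4-ene-1,3-dione, enol of 2,2,4,4-tetramethylcyclohexane-1,3,5-trione) | O=C1C=C(O)C(C)(C)C(=O)C1(C)C | intermediate
8 | 3-methylbutanal | CC(C)CC=O | starting material
9 | Mannich base, racemic 5-hydroxy-2,2,6,6-tetramethyl-4-[3-methyl-1-(piperidin-1-yl)butyl]cyclohex-4-ene-1,3-dione | CC(C)CC(N1CCCCC1)C1=C(O)C(C)(C)C(=O)C(C)(C)C1=O | intermediate
10 | 2,2,4,4-tetramethyl-6-(3-methylbutylidene)cyclohexane-1,3,5-trione | CC(C)CC=C1C(=O)C(C)(C)C(=O)C(C)(C)C1=O | intermediate
11 | 2-methylbenzene-1,3,5-triol | Cc1c(O)cc(O)cc1O | starting material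
12 | 3-phenylpropanoyl chloride | O=C(Cl)CCc1ccccc1 | starting material
13 | 3-phenyl-1-(2,4,6-trihydroxy-3-methylphenyl)propan-1-one | Cc1c(O)cc(O)c(C(=O)CCc2ccccc2)c1O | intermediate
14 | 5-hydroxy-2,2,6,6-tetramethyl-4-{(1S)-3-methyl-1-[2,4,6-trihydroxy-3-methyl-5-(3-phenylpropanoyl)phenyl]butyl}cyclohex-4-ene-1,3-dione | Cc1c(O)c(C(=O)CCc2ccccc2)c(O)c([C@H](CC(C)C)C2=C(O)C(C)(C)C(=O)C(C)(C)C2=O)c1O | target

Total step count: 5. Longest linear sequence: 4 steps (steps 1, 2, 3 and 5); step 4 is a one-step branch.

Steps most likely to fail

Step 5 may suffer from low enantiofacial discrimination, from sequestration of the basic catalyst by the acidic enol of the product, or from erosion of the stereocentre by retro-Michael reaction and re-addition. The fallback gives up asymmetric catalysis. It sets out from 10 and 13, which are united under achiral conditions (Et3N, THF, 0 °C) to the racemic adduct F1. The enantiomers are then separated by preparative HPLC on an amylose tris(3,5-dimethylphenylcarbamate) phase, and the (S)-enantiomer is 14, where the route is rejoined. The (R)-enantiomer can be re-equilibrated with base and recycled.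

Step 2 may suffer from O-acylation or amide formation (from the liberated diisopropylamine) competing with C-acylation of the enolate by the ketene, or from a sluggish ring closure between two fully substituted carbons. The fallback separates the two bond formations and avoids the ketene. It sets out from 3, which is C-acylated under soft enolisation (MgBr2·OEt2, i-Pr2NEt, 1-(2-methylpropanoyl)-1H-benzotriazole, CH2Cl2) to the isolable 3,5-dioxo ester methyl 2,2,6-trimethyl-3,5-dioxoheptanoate F2. This is ring-closed in a separate, thermodynamically driven Dieckmann step (KOt-Bu, THF, reflux; acidic work-up), and the route is rejoined at 7.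

Step 3 may suffer from addition of a second molecule of 7 to the alkylidene, from drift of the exocyclic double bond into the side chain (dienol formation), or from oligomerisation of 10 on handling. The fallback inverts the polarity of the union and never forms 10. It sets out from 13, which is aminoalkylated at its free ring carbon with 8 and piperidine (EtOH, rt) to the phenolic Mannich base 1-{2,4,6-trihydroxy-3-methyl-5-[3-methyl-1-(piperidin-1-yl)butyl]phenyl}-3-phenylpropan-1-one F3. Gentle heating of this with 7 (toluene, 60–80 °C) should release piperidine and an ortho-quinone methide, which the enol carbon of 7 intercepts to give the racemic adduct F1. Resolution by preparative HPLC on the chiral phase, as above, rejoins the route at 14.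

Further compounds
F1 | step 5 | racemic 5-hydroxy-2,2,6,6-tetramethyl-4-{3-methyl-1-[2,4,6-trihydroxy-3-methyl-5-(3-phenylpropanoyl)phenyl]butyl}cyclohex-4-ene-1,3-dione | Cc1c(O)c(C(=O)CCc2ccccc2)c(O)c(C(CC(C)C)C2=C(O)C(C)(C)C(=O)C(C)(C)C2=O)c1O
F2 | step 2 | methyl 2,2,6-trimethyl-3,5-dioxoheptanoate | CC(C)C(=O)CC(=O)C(C)(C)C(=O)OC
F3 | step 3 | 1-{2,4,6-trihydroxy-3-methyl-5-[3-methyl-1-(piperidin-1-yl)butyl]phenyl}-3-phenylpropan-1-one (racemic) | Cc1c(O)c(C(=O)CCc2ccccc2)c(O)c(C(CC(C)C)N2CCCCC2)c1O
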